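**Retrosynthetic overview**
1. The target comes from global hydrogenolysis of its 21-fold benzyl ether. That ether comes from two Lewis-acid C4→C8 Friedel–Crafts couplings of one C4-activated gallate electrophile, first with the monomeric gallate and then with the resulting dimer. Nucleophile and electrophile both derive from one monomer, tetra-O-benzyl-(−)-epicatechin, so all three pyran rings share one origin.
2. The monomer comes from dynamic kinetic hydrogenation of the racemic flavan-3-one, which sets C2 and C3 as 2,3-cis. The ketone comes from oxidative ring expansion of a flat, achiral 2-benzylbenzofuran.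
3. Key event: the five-membered furan ring (O1, C3, C4, C4a, C8a, flavan numbering) opens and recloses as the six-membered pyran ring (O1, C2, C3, C4, C4a, C8a). The exocyclic benzylic CH2 enters the ring as C2, and the transferred oxygen atom becomes O3.
4. Enabling feature: O1–C8a–C4a–C4 on the phloroglucinol A ring is a latent o-quinone methide stabilised by the 5- and 7-oxygens. C2 lies between C3=O and the B ring, so the oxatriene O1=C8a–C4a=C4–C3=C2 is within reach.
5. Ring order: the A, B and galloyl benzene rings are bought. The furan ring is made in step 2 and becomes the pyran ring in step 5. After that the units are only joined (steps 10 and 11).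

Key step: step 5

Remark: flavan numbering is used for all units. The enantiomer of the Ru catalyst in step 6 is assigned by analogy with 2-arylcycloalkanones, and the mirror-image complex is used if the sense of induction is opposite.

**Step 1**
Reactants: 1 2,4,6-trihydroxybenzaldehyde
Product: 2 2,4-bis(benzyloxy)-6-hydroxybenzaldehyde
Conditions: BnBr (2.1 equiv), K2CO3, DMF, 0 °C → rt
Reagents that add atoms: benzyl bromide, BrCc1ccccc1
Why: Williamson etherification should take the para OH and one ortho OH, while the last ortho OH is held back by its hydrogen bond to the formyl group.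

**Step 2**
Reactants: 2 2,4-bis(benzyloxy)-6-hydroxybenzaldehyde; 3 2-bromo-1-[3,4-bis(benzyloxy)phenyl]ethan-1-one
Product: 5 [4,6-bis(benzyloxy)-1-benzofuran-2-yl][3,4-bis(benzyloxy)phenyl]methanone, via phenacyl aryl ether 4 (not isolated)
Conditions: K2CO3, DMF, 80 °C
Reagents that add atoms: none
Why: Rap–Stoermer benzofuran synthesis, in which phenoxide O-alkylation by the α-bromoketone is followed by intramolecular aldol condensation of the activated OCH2 onto the ortho formyl group and dehydration to the aromatic furan ring.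

**Step 3**
Reactants: 5 the 2-aroylbenzofuran
Product: 6 rac-[4,6-bis(benzyloxy)-1-benzofuran-2-yl][3,4-bis(benzyloxy)phenyl]methanol
Conditions: NaBH4, THF–MeOH, 0 °C
Reagents that add atoms: none
Why: Borohydride 1,2-reduction of the diaryl-type ketone gives a racemic carbinol centre that is erased in step 4.

**Step 4**
Reactants: 6 the benzofuranyl aryl carbinol
Product: 7 4,6-bis(benzyloxy)-2-[3,4-bis(benzyloxy)benzyl]-1-benzofuran
Conditions: Et3SiH, TFA, CH2Cl2, −40 °C
Reagents that add atoms: none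
Why: Ionic (Kursanov–Parnes) deoxygenation works because the carbinol ionises at low temperature to a cation stabilised by the p-benzyloxy B ring and the furan ring, and silane hydride traps it before the benzofuran itself is protonated.

**Step 5**
Reactants: 7 4,6-bis(benzyloxy)-2-[3,4-bis(benzyloxy)benzyl]-1-benzofuran
Product: 11 rac-5,7-bis(benzyloxy)-2-[3,4-bis(benzyloxy)phenyl]chroman-3-one, via benzofuran 2,3-epoxide 8 (not isolated), via Z o-quinone methide ketone 9 (not isolated), via 2H-chromen-3-ol 10 (not isolated)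
Conditions: DMDO (1.05 equiv), CH2Cl2–acetone, 4 Å MS, −78 → −30 °C; then Et3N (0.2 equiv), −30 → 0 °C
Reagents that add atoms: dimethyldioxirane, CC1(C)OO1
Why: Proposed new method: dimethyldioxirane should transfer its oxygen to the furan C=C bond of 7, the most electron-rich π bond because O1 and both A-ring benzyloxy groups feed into it, and epoxide 8 should open at the C4–O bond (a 2,4,6-trioxygenated benzylic position) and release O1 from C3, the known valence isomerisation of benzofuran epoxides to o-quinone methides, giving 9 with the Z geometry inherited from the ring. Amine-catalysed enolisation of 9, possible only towards C2 because C4 is sp2, gives the oxatriene O1=C8a–C4a=C4–C3(OH)=C2, which closes the pyran ring by a thermal disrotatory oxa-6π electrocyclisation (O1–C2 bond) driven by rearomatisation of ring A, and enol 10 tautomerises to ketone 11. The closest known reaction types are the Achmatowicz oxidative ring expansion of furfuryl systems, the dioxirane epoxidation of benzofurans and the electrocyclisation of vinyl o-quinone methides to 2H-chromenes, and their combination on a 2-benzylbenzofuran is new. The only new stereocentre, C2, forms without control and stays configurationally labile (α to C3=O, benzylic, α-oxygenated), which is wanted because step 6 sets it dynamically. The step needs site-selective oxidation, secured by one equivalent of a neutral oxidant at low temperature and the enol-ether character of the furan bond, and it needs ring opening rather than a 1,2-benzyl shift, favoured by the 5- and 7-oxygen donors that stabilise the quinone methide and by adding the base only after the oxidant is consumed.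

**Step 6**
Reactants: 11 rac-flavan-3-one
Product: 12 5,7,3',4'-tetra-O-benzyl-(−)-epicatechin (2R,3R)
Conditions: H2 (50 atm), RuCl2[(R)-Xyl-SDP][(S,S)-DPEN] (cat.), KOtBu (cat.), iPrOH–toluene, rt
Reagents that add atoms: none
Why: In this Noyori-type bifunctional Ru hydrogenation with dynamic kinetic resolution, as shown for 2-arylcycloalkanones and α-aryloxy ketones, KOtBu racemises C2 through the enolate faster than reduction and the catalyst should reduce the (2R)-ketone preferentially, delivering hydride to C3 anti to the 2-aryl group to set 2R,3R (2,3-cis).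

**Step 7**
Reactants: 12 tetra-O-benzyl-(−)-epicatechin; 13 3,4,5-tris(benzyloxy)benzoic acid
Product: 14 5,7,3',4'-tetra-O-benzyl-(−)-epicatechin 3-O-[3,4,5-tris(benzyloxy)benzoate]
Conditions: DCC, DMAP, CH2Cl2, rt
Reagents that add atoms: none
Why: Steglich esterification of the secondary 3-OH touches no stereocentre.

**Step 8**
Reactants: 12 tetra-O-benzyl-(−)-epicatechin
Product: 15 5,7,3',4'-tetra-O-benzyl-4β-(2-ethoxyethoxy)-(−)-epicatechin (2,3-cis-3,4-trans)
Conditions: DDQ, 2-ethoxyethanol, CH2Cl2, rt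
Reagents that add atoms: 2-ethoxyethanol, CCOCCO
Why: In this DDQ oxidative benzylic etherification, known for benzylated flavan-3-ols, hydride abstraction from C4–H (activated by three A-ring oxygens) gives the C4 cation, which the alcohol should trap from the β face anti to the 3-substituent.

**Step 9**
Reactants: 15 the 4β-(2-ethoxyethoxy) alcohol; 13 3,4,5-tris(benzyloxy)benzoic acid
Product: 16 5,7,3',4'-tetra-O-benzyl-4β-(2-ethoxyethoxy)-(−)-epicatechin 3-O-[3,4,5-tris(benzyloxy)benzoate]
Conditions: DCC, DMAP, CH2Cl2, rt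
Reagents that add atoms: none
Why: Steglich esterification under neutral conditions should leave the acid-labile C4 ether and all stereocentres untouched.

**Step 10**
Reactants: 16 C4-activated gallate (electrophile); 14 monomeric gallate (nucleophile, 4 equiv, excess recovered)
Product: 17 tetradeca-O-benzyl epicatechin-3-O-gallate-(4β→8)-epicatechin-3-O-gallate
Conditions: TMSOTf (cat.), CH2Cl2, −78 °C
Reagents that add atoms: none
Why: In this Friedel–Crafts-type flavan 4→8 coupling, ionisation of the C4 ether gives the A-ring-stabilised cation whose α face is shielded by the participating 3-O-galloyl group, so C8 of 14, the most accessible nucleophilic A-ring position, should attack from the β face and set C4 as 3,4-trans.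

**Step 11**
Reactants: 16 C4-activated gallate (electrophile, added slowly); 17 dimer (nucleophile, 2 equiv)
Product: 18 henicosa-O-benzyl procyanidin C1 3,3',3''-tri-O-gallate
Conditions: TMSOTf (cat.), CH2Cl2, −78 → −40 °C
Reagents that add atoms: none
Why: The same Friedel–Crafts-type coupling applies, since the only free C8 of 17 is on its upper unit and should be the most reactive site, and galloyl participation again directs β attack to set the second C4 as 3,4-trans.

**Step 12**
Reactants: 18 the 21-fold benzyl ether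
Product: 19 procyanidin C1 3,3',3''-tri-O-gallate (target)
Conditions: H2 (1 atm), Pd(OH)2/C, THF–MeOH–H2O, rt
Reagents that add atoms: none
Why: Hydrogenolysis of all aryl benzyl ethers under neutral conditions should spare the gallate esters, the interflavan bonds and all eight stereocentres.

**Compound list**
1 | 2,4,6-trihydroxybenzaldehyde | O=Cc1c(O)cc(O)cc1O | starting material
2 | 2,4-bis(benzyloxy)-6-hydroxybenzaldehyde | O=Cc1c(O)cc(OCc2ccccc2)cc1OCc1ccccc1 | intermediate
3 | 2-bromo-1-[3,4-bis(benzyloxy)phenyl]ethan-1-one | O=C(CBr)c1ccc(OCc2ccccc2)c(OCc2ccccc2)c1 | starting material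
4 | 2,4-bis(benzyloxy)-6-{2-[3,4-bis(benzyloxy)phenyl]-2-oxoethoxy}benzaldehyde (not isolated) | O=Cc1c(OCC(=O)c2ccc(OCc3ccccc3)c(OCc3ccccc3)c2)cc(OCc2ccccc2)cc1OCc1ccccc1 | intermediate
5 | [4,6-bis(benzyloxy)-1-benzofuran-2-yl][3,4-bis(benzyloxy)phenyl]methanone | O=C(c1cc2c(OCc3ccccc3)cc(OCc3ccccc3)cc2o1)c1ccc(OCc2ccccc2)c(OCc2ccccc2)c1 | intermediate
6 | rac-[4,6-bis(benzyloxy)-1-benzofuran-2-yl][3,4-bis(benzyloxy)phenyl]methanol | OC(c1cc2c(OCc3ccccc3)cc(OCc3ccccc3)cc2o1)c1ccc(OCc2ccccc2)c(OCc2ccccc2)c1 | intermediate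
7 | 4,6-bis(benzyloxy)-2-[3,4-bis(benzyloxy)benzyl]-1-benzofuran | C(c1cc2c(OCc3ccccc3)cc(OCc3ccccc3)cc2o1)c1ccc(OCc2ccccc2)c(OCc2ccccc2)c1 | intermediate
8 | 2,3-epoxide of 7 (racemic, cis-fused, not isolated) | C(C12OC1c1c(OCc3ccccc3)cc(OCc3ccccc3)cc1O2)c1ccc(OCc2ccccc2)c(OCc2ccccc2)c1 | intermediate
9 | (6Z)-3,5-bis(benzyloxy)-6-{3-[3,4-bis(benzyloxy)phenyl]-2-oxopropylidene}cyclohexa-2,4-dien-1-one (not isolated) | O=C1C=C(OCc2ccccc2)C=C(OCc2ccccc2)/C1=C/C(=O)Cc1ccc(OCc2ccccc2)c(OCc2ccccc2)c1 | intermediate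
10 | rac-5,7-bis(benzyloxy)-2-[3,4-bis(benzyloxy)phenyl]-2H-chromen-3-ol (not isolated) | OC1=Cc2c(OCc3ccccc3)cc(OCc3ccccc3)cc2OC1c1ccc(OCc2ccccc2)c(OCc2ccccc2)c1 | intermediate
11 | rac-5,7-bis(benzyloxy)-2-[3,4-bis(benzyloxy)phenyl]chroman-3-one | O=C1Cc2c(OCc3ccccc3)cc(OCc3ccccc3)cc2OC1c1ccc(OCc2ccccc2)c(OCc2ccccc2)c1 | intermediate
12 | 5,7,3',4'-tetra-O-benzyl-(−)-epicatechin (2R,3R) | O[C@@H]1Cc2c(OCc3ccccc3)cc(OCc3ccccc3)cc2O[C@@H]1c1ccc(OCc2ccccc2)c(OCc2ccccc2)c1 | intermediate
13 | 3,4,5-tris(benzyloxy)benzoic acid | O=C(O)c1cc(OCc2ccccc2)c(OCc2ccccc2)c(OCc2ccccc2)c1 | starting material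
14 | tetra-O-benzyl-(−)-epicatechin 3-O-[3,4,5-tris(benzyloxy)benzoate] | O=C(O[C@@H]1Cc2c(OCc3ccccc3)cc(OCc3ccccc3)cc2O[C@@H]1c1ccc(OCc2ccccc2)c(OCc2ccccc2)c1)c1cc(OCc2ccccc2)c(OCc2ccccc2)c(OCc2ccccc2)c1 | intermediate
15 | tetra-O-benzyl-4β-(2-ethoxyethoxy)-(−)-epicatechin | O[C@@H]1[C@@H](OCCOCC)c2c(OCc3ccccc3)cc(OCc3ccccc3)cc2O[C@@H]1c1ccc(OCc2ccccc2)c(OCc2ccccc2)c1 | intermediate
16 | tetra-O-benzyl-4β-(2-ethoxyethoxy)-(−)-epicatechin 3-O-[3,4,5-tris(benzyloxy)benzoate] | O=C(O[C@@H]1[C@@H](OCCOCC)c2c(OCc3ccccc3)cc(OCc3ccccc3)cc2O[C@@H]1c1ccc(OCc2ccccc2)c(OCc2ccccc2)c1)c1cc(OCc2ccccc2)c(OCc2ccccc2)c(OCc2ccccc2)c1 | intermediate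
17 | tetradeca-O-benzyl epicatechin-3-O-gallate-(4β→8)-epicatechin-3-O-gallate | O=C(O[C@@H]1[C@@H](c2c(OCc4ccccc4)cc(OCc4ccccc4)c3c2O[C@H](c2ccc(OCc4ccccc4)c(OCc4ccccc4)c2)[C@H](OC(=O)c2cc(OCc4ccccc4)c(OCc4ccccc4)c(OCc4ccccc4)c2)C3)c2c(OCc3ccccc3)cc(OCc3ccccc3)cc2O[C@@H]1c1ccc(OCc2ccccc2)c(OCc2ccccc2)c1)c1cc(OCc2ccccc2)c(OCc2ccccc2)c(OCc2ccccc2)c1 | intermediate
18 | henicosa-O-benzyl procyanidin C1 3,3',3''-tri-O-gallate | O=C(O[C@@H]1[C@@H](c2c(OCc4ccccc4)cc(OCc4ccccc4)c3c2O[C@H](c2ccc(OCc4ccccc4)c(OCc4ccccc4)c2)[C@H](OC(=O)c2cc(OCc4ccccc4)c(OCc4ccccc4)c(OCc4ccccc4)c2)C3)c2c(OCc3ccccc3)cc(OCc3ccccc3)c([C@H]3c4c(OCc5ccccc5)cc(OCc5ccccc5)cc4O[C@H](c4ccc(OCc5ccccc5)c(OCc5ccccc5)c4)[C@@H]3OC(=O)c3cc(OCc4ccccc4)c(OCc4ccccc4)c(OCc4ccccc4)c3)c2O[C@@H]1c1ccc(OCc2ccccc2)c(OCc2ccccc2)c1)c1cc(OCc2ccccc2)c(OCc2ccccc2)c(OCc2ccccc2)c1 | intermediate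
19 | procyanidin C1 3,3',3''-tri-O-gallate | O=C(O[C@@H]1[C@@H](c2c(O)cc(O)c3c2O[C@H](c2ccc(O)c(O)c2)[C@H](OC(=O)c2cc(O)c(O)c(O)c2)C3)c2c(O)cc(O)c([C@H]3c4c(O)cc(O)cc4O[C@H](c4ccc(O)c(O)c4)[C@@H]3OC(=O)c3cc(O)c(O)c(O)c3)c2O[C@@H]1c1ccc(O)c(O)c1)c1cc(O)c(O)c(O)c1 | target

**Total step count:** 12. **Longest linear sequence:** 11 (steps 1–6, 8–12).

**Steps most likely to fail**

Step 5 (proposed new method). The opened epoxide may undergo semipinacol-type 1,2-migration of the benzyl group. The quinone methide may dimerise or be captured by adventitious nucleophiles before it enolises. The enol may also be over-oxidised. The fallback uses known chemistry, sets out from 2 and comes back at 11, and the ring is still grown from five to six atoms. Wittig methoxymethylenation of 2 gives the enol ether 3,5-bis(benzyloxy)-2-(2-methoxyvinyl)phenol F1. Mild acid hydrolysis frees the arylacetaldehyde, which closes to the lactol 4,6-bis(benzyloxy)-2,3-dihydro-1-benzofuran-2-ol F2. Treatment of F2 with [3,4-bis(benzyloxy)benzyl]dimethylsulfonium tetrafluoroborate and two equivalents of base is a sulfur-ylide epoxidation of the ring-opened hydroxy aldehyde. It inserts the benzylic carbon and gives the racemic trans-epoxide 3,5-bis(benzyloxy)-2-({3-[3,4-bis(benzyloxy)phenyl]oxiran-2-yl}methyl)phenol F3. PPTS then closes the phenol onto the benzylic epoxide carbon (6-endo, inversion) to give the racemic 2,3-trans alcohol rac-tetra-O-benzylcatechin F4. Dess–Martin oxidation gives 11.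

Step 6. Racemisation of C2 may be slow relative to reduction, or the catalyst may discriminate poorly between the two benzylic flanks of the ketone. Either would erode enantiomeric and diastereomeric purity. The fallback replaces asymmetric catalysis by substrate control plus resolution, sets out from 11 and comes back at 12. L-Selectride reduction, with hydride delivered anti to the 2-aryl group, gives the racemic cis alcohol rac-tetra-O-benzylepicatechin F5. Its enantiomers are separated by preparative chromatography on a chiral stationary phase, and the (2R,3R) enantiomer is 12.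

Step 11. The electrophile may self-condense through its own free C8, and attack may occur at other A-ring positions of the dimer. Both lead to oligomer mixtures. The fallback caps the electrophile, sets out from 16 and comes back at 19. NBS in CH2Cl2 at low temperature brominates C8 to give the 8-bromo electrophile 8-bromo-16 F6, which can no longer act as a nucleophile. TMSOTf coupling of F6 with 17 gives the capped trimer 8-bromo-18 F7. Final hydrogenolysis over Pd(OH)2/C with Et3N removes the bromine together with the 21 benzyl groups and gives 19.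

**Further compounds**
F1 | step 5 | 3,5-bis(benzyloxy)-2-(2-methoxyvinyl)phenol (E/Z mixture) | COC=Cc1c(O)cc(OCc2ccccc2)cc1OCc1ccccc1
F2 | step 5 | 4,6-bis(benzyloxy)-2,3-dihydro-1-benzofuran-2-ol | OC1Cc2c(OCc3ccccc3)cc(OCc3ccccc3)cc2O1
F3 | step 5 | racemic trans-3,5-bis(benzyloxy)-2-({3-[3,4-bis(benzyloxy)phenyl]oxiran-2-yl}methyl)phenol (both enantiomers) | Oc1cc(OCc2ccccc2)cc(OCc2ccccc2)c1C[C@@H]1O[C@H]1c1ccc(OCc2ccccc2)c(OCc2ccccc2)c1.Oc1cc(OCc2ccccc2)cc(OCc2ccccc2)c1C[C@H]1O[C@@H]1c1ccc(OCc2ccccc2)c(OCc2ccccc2)c1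
F4 | step 5 | rac-5,7,3',4'-tetra-O-benzylcatechin (2,3-trans, both enantiomers) | O[C@H]1Cc2c(OCc3ccccc3)cc(OCc3ccccc3)cc2O[C@@H]1c1ccc(OCc2ccccc2)c(OCc2ccccc2)c1.O[C@@H]1Cc2c(OCc3ccccc3)cc(OCc3ccccc3)cc2O[C@H]1c1ccc(OCc2ccccc2)c(OCc2ccccc2)c1
F5 | step 6 | rac-5,7,3',4'-tetra-O-benzylepicatechin (2,3-cis, both enantiomers) | O[C@@H]1Cc2c(OCc3ccccc3)cc(OCc3ccccc3)cc2O[C@@H]1c1ccc(OCc2ccccc2)c(OCc2ccccc2)c1.O[C@H]1Cc2c(OCc3ccccc3)cc(OCc3ccccc3)cc2O[C@H]1c1ccc(OCc2ccccc2)c(OCc2ccccc2)c1
F6 | step 11 | 8-bromo-tetra-O-benzyl-4β-(2-ethoxyethoxy)-(−)-epicatechin 3-O-[3,4,5-tris(benzyloxy)benzoate] | O=C(O[C@@H]1[C@@H](OCCOCC)c2c(OCc3ccccc3)cc(OCc3ccccc3)c(Br)c2O[C@@H]1c1ccc(OCc2ccccc2)c(OCc2ccccc2)c1)c1cc(OCc2ccccc2)c(OCc2ccccc2)c(OCc2ccccc2)c1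
F7 | step 11 | henicosa-O-benzyl procyanidin C1 tri-O-gallate brominated at C8 of the top unit | O=C(O[C@@H]1[C@@H](c2c(OCc4ccccc4)cc(OCc4ccccc4)c3c2O[C@H](c2ccc(OCc4ccccc4)c(OCc4ccccc4)c2)[C@H](OC(=O)c2cc(OCc4ccccc4)c(OCc4ccccc4)c(OCc4ccccc4)c2)C3)c2c(OCc3ccccc3)cc(OCc3ccccc3)c([C@H]3c4c(OCc5ccccc5)cc(OCc5ccccc5)c(Br)c4O[C@H](c4ccc(OCc5ccccc5)c(OCc5ccccc5)c4)[C@@H]3OC(=O)c3cc(OCc4ccccc4)c(OCc4ccccc4)c(OCc4ccccc4)c3)c2O[C@@H]1c1ccc(OCc2ccccc2)c(OCc2ccccc2)c1)c1cc(OCc2ccccc2)c(OCc2ccccc2)c(OCc2ccccc2)c1
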